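**Plan**
- Retrosynthesis: cut both aryl ether bonds O1–C8a and O1''–C8a'' together, then the central C3–C3'' bond (which divides the target into two identical halves), then the aryl ketone bond C4–C4a of the monomer, leaving a chiral hydroxy Weinreb amide and a fluoroarene.
- Forward: the lithiated fluoroarene (ring A) is joined to the amide to give a beta-hydroxy ketone; two molecules of its dianion are coupled oxidatively at C3–C3''; the two pyranone rings C and C'' then close in one operation; desilylation ends the route.
- Enabling feature: in the dimer each carbinol oxygen (future O1) sits beta to a C4 carbonyl whose ring A carries fluorine at C8a, ortho to that carbonyl. O1 reaches C8a through a six-membered transition state, C4=O takes up the charge, and the C2 symmetry makes both closures the same event.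
- Stereochemistry: C2 and C2'' (S) come from asymmetric transfer hydrogenation of a beta-keto ester. C3 and C3'' (R) come from chelate-controlled anti coupling, and this 2,3-trans arrangement is also the thermodynamically preferred one in each chromanone.
- Helpers: fluorine at C8a (leaving group, lost in the key step) and triisopropylsilyl groups on the C7 oxygens (removed last).

Key step: step 6

Remark: lithiation of the silyl ether 2 is taken to occur only at the carbon flanked by fluorine and methoxy, the bulky silyloxy group shielding its two neighbours.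

**Step 1**
Reactants: 1 3-fluoro-5-methoxyphenol
Product: 2 (3-fluoro-5-methoxyphenoxy)triisopropylsilane
Conditions: i-Pr3SiCl, imidazole, DMF, rt
Reagents that add atoms: triisopropylsilyl chloride, CC(C)[Si](Cl)(C(C)C)C(C)C
Why: Imidazole-promoted silylation of the phenol installs a bulky, non-directing silyl ether that protects the future C7 oxygen and shields its two ortho positions from the later lithiation.

**Step 2**
Reactants: 3 methyl 3-(4-methoxyphenyl)-3-oxopropanoate
Product: 4 methyl (3S)-3-hydroxy-3-(4-methoxyphenyl)propanoate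
Conditions: RuCl[(S,S)-TsDPEN](p-cymene) (1 mol %), HCO2H/Et3N (5:2), 40 °C
Reagents that add atoms: none
Why: Noyori–Ikariya asymmetric transfer hydrogenation of the aryl ketone should set the carbinol (future C2) as S through the catalyst-controlled six-membered hydride transfer that gives (S)-alcohols from aryl alkyl ketones with the (S,S)-catalyst (the antipodal catalyst would be used if the sense proved opposite), and the ester is untouched.

**Step 3**
Reactants: 4 methyl (3S)-3-hydroxy-3-(4-methoxyphenyl)propanoate
Product: 5 (3S)-3-hydroxy-N-methoxy-3-(4-methoxyphenyl)-N-methylpropanamide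
Conditions: MeNH(OMe)·HCl, i-PrMgCl (excess), THF, −20 to 0 °C
Reagents that add atoms: N,O-dimethylhydroxylamine hydrochloride, CNOC.Cl
Why: Direct ester-to-Weinreb-amide conversion by the chloromagnesium amide of N,O-dimethylhydroxylamine makes and breaks no bond at the carbinol carbon, whose hydroxyl only consumes one further equivalent of base, so the S configuration should be kept.

**Step 4**
Reactants: 2 (3-fluoro-5-methoxyphenoxy)triisopropylsilane; 5 (3S)-3-hydroxy-N-methoxy-3-(4-methoxyphenyl)-N-methylpropanamide
Product: 9 (3S)-1-[2-fluoro-6-methoxy-4-(triisopropylsilyloxy)phenyl]-3-hydroxy-3-(4-methoxyphenyl)propan-1-one, via aryllithium 6 (not isolated), via lithium alkoxide 7 (not isolated), via tetrahedral adduct 8 (not isolated)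
Conditions: 2 (2.4 equiv), n-BuLi (2.3 equiv), THF, −78 °C; then 5, −78 to −60 °C; AcOH, −78 °C
Reagents that add atoms: none
Why: Directed ortho-lithiation at the carbon acidified by both F and OMe is followed by a Weinreb ketone synthesis in which the first equivalent of 6 deprotonates the hydroxyl and the second adds to the amide, the chelated adduct 8 releasing the ketone only on acidic quench so that neither over-addition nor contact of the free ketone with base should occur.

**Step 5**
Reactants: 9 (3S)-1-[2-fluoro-6-methoxy-4-(triisopropylsilyloxy)phenyl]-3-hydroxy-3-(4-methoxyphenyl)propan-1-one; 9 (3S)-1-[2-fluoro-6-methoxy-4-(triisopropylsilyloxy)phenyl]-3-hydroxy-3-(4-methoxyphenyl)propan-1-one (a second molecule of the same compound)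
Product: 11 (2R,3R)-1,4-bis[2-fluoro-6-methoxy-4-(triisopropylsilyloxy)phenyl]-2,3-bis[(S)-hydroxy(4-methoxyphenyl)methyl]butane-1,4-dione, via dilithium alkoxide-enolate 10 (not isolated)
Conditions: LiN(i-Pr)2 (2.15 equiv per molecule of 9), THF, −78 to −40 °C; CuCl2 (1.1 equiv per molecule of 9) in DMF, −78 °C; AcOH, −78 °C
Reagents that add atoms: none
Why: Proposed new method: double deprotonation of each of the two molecules of 9 gives the dilithium alkoxide–(Z)-enolate 10 as a six-membered lithium chelate in which the O–Li group cannot leave (no beta-elimination to the chalcone) and the already anionic alpha-carbon cannot be expelled (no retro-aldol); one-electron oxidation by CuCl2 should then join two chelated alpha-keto radicals or copper enolates at C3, each on the chelate face anti to the C2 aryl group (the facial sense of the Fráter–Seebach alkylation), so that both new centres are R and the C2-symmetric anti,anti dimer results from two molecules of 9 with loss of two hydrogen atoms, homochiral pairing also raising the enantiomeric purity (Horeau principle); the closest known reaction types are the CuCl2-mediated oxidative dimerisation of lithium ketone enolates to 1,4-diketones and the anti-selective alkylation of beta-hydroxy carbonyl dianions, and the new element is their combination on an O,C-dianion.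

**Step 6**
Reactants: 11 (2R,3R)-1,4-bis[2-fluoro-6-methoxy-4-(triisopropylsilyloxy)phenyl]-2,3-bis[(S)-hydroxy(4-methoxyphenyl)methyl]butane-1,4-dione
Product: 14 (2S,3R,2''S,3''R)-5,5''-dimethoxy-2,2''-bis(4-methoxyphenyl)-7,7''-bis(triisopropylsilyloxy)-3,3''-bichroman-4,4''-dione, via dipotassium dialkoxide 12 (not isolated), via monocyclised alkoxide 13 (not isolated)
Conditions: KN(SiMe3)2 (2.05 equiv), THF (0.01 M), −78 to −30 °C; AcOH, −78 °C
Reagents that add atoms: none
Why: KN(SiMe3)2 converts both carbinol hydroxyls into potassium alkoxides, and each alkoxide oxygen (future O1) adds to the fluorine-bearing carbon C8a of its own ring A, ortho to the C4 carbonyl, giving a Meisenheimer adduct whose charge rests on the C4 carbonyl oxygen and which then expels KF (intramolecular SNAr, addition then elimination). The closest known reaction type is the base-mediated SNAr cyclisation of 2-fluoroaryl ketones bearing a suitably placed oxygen nucleophile to chroman-4-ones and xanthones. Each pyranone ring (ring C, then ring C'') closes in the 6-endo-trig mode, the attacked C8a=C4a bond lying inside the new six-membered ring and being conjugated to C4=O. No stereocentre is created at the bond-forming atoms: C2 and C2'' keep the S configuration because the C2–O bond is never broken, and C3 and C3'' keep the R configuration from step 5, which places all four substituents equatorial on the two half-chairs, so any enolisation at C3 should only return the same 2,3-trans isomer. The step needs closure to outrun retro-aldol loss of 4-methoxybenzaldehyde and needs each alkoxide to choose its own ring; the first is served by the low temperature, the six-membered transition state and the fluoride ortho to the carbonyl, the second by six- over seven-membered ring formation. The C7 silyl ethers keep ring A from becoming a phenoxide that would switch the SNAr off, and they should survive because KF is insoluble in THF.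

**Step 7**
Reactants: 14 (2S,3R,2''S,3''R)-5,5''-dimethoxy-2,2''-bis(4-methoxyphenyl)-7,7''-bis(triisopropylsilyloxy)-3,3''-bichroman-4,4''-dione
Product: 15 4',4''',5,5''-tetramethylchamaejasmin
Conditions: Bu4NF, AcOH (1:1, 2.4 equiv), THF, 0 °C
Reagents that add atoms: none
Why: Fluoride-mediated cleavage of the two aryl silyl ethers (the acyl-stabilised phenoxides leave silicon readily) is buffered with acetic acid so that no basic fluoride or phenoxide can enolise C3 or open the pyranone rings.

**Compound list**
1 | 3-fluoro-5-methoxyphenol | COc1cc(O)cc(F)c1 | starting material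
2 | (3-fluoro-5-methoxyphenoxy)triisopropylsilane | COc1cc(F)cc(O[Si](C(C)C)(C(C)C)C(C)C)c1 | intermediate
3 | methyl 3-(4-methoxyphenyl)-3-oxopropanoate | COC(=O)CC(=O)c1ccc(OC)cc1 | starting material
4 | methyl (3S)-3-hydroxy-3-(4-methoxyphenyl)propanoate | COC(=O)C[C@H](O)c1ccc(OC)cc1 | intermediate
5 | (3S)-3-hydroxy-N-methoxy-3-(4-methoxyphenyl)-N-methylpropanamide | CON(C)C(=O)C[C@H](O)c1ccc(OC)cc1 | intermediate
6 | [2-fluoro-6-methoxy-4-(triisopropylsilyloxy)phenyl]lithium (not isolated) | [Li]c1c(F)cc(O[Si](C(C)C)(C(C)C)C(C)C)cc1OC | intermediate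
7 | lithium alkoxide of 5 (not isolated) | CON(C)C(=O)C[C@H](O[Li])c1ccc(OC)cc1 | intermediate
8 | dilithium tetrahedral adduct of 6 and 7 (not isolated; hemiaminal carbon undefined) | CON(C)C(O[Li])(C[C@H](O[Li])c1ccc(OC)cc1)c1c(F)cc(O[Si](C(C)C)(C(C)C)C(C)C)cc1OC | intermediate
9 | (3S)-1-[2-fluoro-6-methoxy-4-(triisopropylsilyloxy)phenyl]-3-hydroxy-3-(4-methoxyphenyl)propan-1-one | COc1ccc([C@@H](O)CC(=O)c2c(F)cc(O[Si](C(C)C)(C(C)C)C(C)C)cc2OC)cc1 | intermediate
10 | dilithium alkoxide–(Z)-enolate of 9 (not isolated) | COc1ccc([C@@H](O[Li])/C=C(\O[Li])c2c(F)cc(O[Si](C(C)C)(C(C)C)C(C)C)cc2OC)cc1 | intermediate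
11 | (2R,3R)-1,4-bis[2-fluoro-6-methoxy-4-(triisopropylsilyloxy)phenyl]-2,3-bis[(S)-hydroxy(4-methoxyphenyl)methyl]butane-1,4-dione | COc1ccc([C@@H](O)[C@H](C(=O)c2c(F)cc(O[Si](C(C)C)(C(C)C)C(C)C)cc2OC)[C@@H](C(=O)c2c(F)cc(O[Si](C(C)C)(C(C)C)C(C)C)cc2OC)[C@H](O)c2ccc(OC)cc2)cc1 | intermediate
12 | dipotassium dialkoxide of 11 (not isolated) | COc1ccc([C@@H](O[K])[C@H](C(=O)c2c(F)cc(O[Si](C(C)C)(C(C)C)C(C)C)cc2OC)[C@@H](C(=O)c2c(F)cc(O[Si](C(C)C)(C(C)C)C(C)C)cc2OC)[C@H](O[K])c2ccc(OC)cc2)cc1 | intermediate
13 | monocyclised potassium alkoxide, one chromanone ring closed (not isolated) | COc1ccc([C@@H](O[K])[C@H](C(=O)c2c(F)cc(O[Si](C(C)C)(C(C)C)C(C)C)cc2OC)[C@H]2C(=O)c3c(OC)cc(O[Si](C(C)C)(C(C)C)C(C)C)cc3O[C@@H]2c2ccc(OC)cc2)cc1 | intermediate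
14 | (2S,3R,2''S,3''R)-5,5''-dimethoxy-2,2''-bis(4-methoxyphenyl)-7,7''-bis(triisopropylsilyloxy)-3,3''-bichroman-4,4''-dione | COc1ccc([C@H]2Oc3cc(O[Si](C(C)C)(C(C)C)C(C)C)cc(OC)c3C(=O)[C@@H]2[C@H]2C(=O)c3c(OC)cc(O[Si](C(C)C)(C(C)C)C(C)C)cc3O[C@@H]2c2ccc(OC)cc2)cc1 | intermediate
15 | 4',4''',5,5''-tetramethylchamaejasmin, (2S,3R,2''S,3''R) | COc1ccc([C@H]2Oc3cc(O)cc(OC)c3C(=O)[C@@H]2[C@H]2C(=O)c3c(OC)cc(O)cc3O[C@@H]2c2ccc(OC)cc2)cc1 | target

**Step count**
Total steps: 7. Longest linear sequence: 6 steps (3 → 4 → 5 → 9 → 11 → 14 → 15).

**Steps most likely to fail**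

Step 5. The dianion may aggregate and resist clean one-electron oxidation, the lithium alkoxide may bind copper unproductively, or facial control in the coupling may be lost. The fallback uses known chemistry and sets out from 9. Silylation (Et3SiCl, imidazole, CH2Cl2) should give the triethylsilyl ether F1. Saegusa-type oxidative dimerisation of the lithium enolate, joining two molecules of F1 (LiN(i-Pr)2, THF, −78 °C; CuCl2, DMF), should give the bis(triethylsilyl) ether dimer F2 as a mixture of epimers at the two new centres. AcOH/THF/H2O at room temperature should unveil the diol epimer mixture F3. The double SNAr of step 6 (KN(SiMe3)2, THF) would then give the bichromanone epimer mixture F4. Catalytic DBU in toluene at room temperature should equilibrate C3 and C3'' by enolisation to the diequatorial trans,trans isomer, which is compound 14, where the route is rejoined.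

Step 6. Retro-aldol fragmentation of the congested dialkoxide may outrun ring closure; recombination would also erode the C2 configuration. Hemiketal formation with the 1,4-related carbonyl may further hold the alkoxide back. The fallback sets out from 9 and closes the ring before the central bond exists. The same SNAr on the unbranched monomer (KN(SiMe3)2, THF, −78 to −30 °C), where no vicinal tertiary centres and no second carbonyl are present, should give the flavanone F5. Soft enolisation (Me3SiOTf, Et3N, CH2Cl2, 0 °C) should give the enol silane F6. Oxidative homocoupling of two molecules of this silyl enol ether (Ag2O, DMSO) should form C3–C3'' on the closed rings, each new bond anti to the C2 aryl group, which for an enantiopure monomer can only give compound 14, where the route is rejoined.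

Step 4. Loss of LiF from aryllithium 6 (aryne formation) may compete with a slow addition of this di-ortho-substituted nucleophile to the alkoxide-bearing amide, or 6 may be spent in proton transfer from the amide alpha-position. The fallback sets out from 6 and changes the bond that joins the halves. Capture of 6 at −78 °C with the small electrophile N-methoxy-N-methylacetamide (AcOH quench) should give the acetophenone F7. Me3SiOTf and Et3N should give the trimethylsilyl enol ether F8. An enantioselective Mukaiyama aldol addition to 4-methoxybenzaldehyde (SiCl4, chiral bisphosphoramide Lewis base catalyst of the antipode that gives the S carbinol, i-Pr2NEt, CH2Cl2, −78 °C; aqueous NaHCO3 work-up) should form the C2–C3 bond and give compound 9, where the route is rejoined.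

**Further compounds**
F1 | step 5 | (3S)-1-[2-fluoro-6-methoxy-4-(triisopropylsilyloxy)phenyl]-3-(4-methoxyphenyl)-3-(triethylsilyloxy)propan-1-one | COc1ccc([C@@H](O[Si](CC)(CC)CC)CC(=O)c2c(F)cc(O[Si](C(C)C)(C(C)C)C(C)C)cc2OC)cc1
F2 | step 5 | 1,4-bis[2-fluoro-6-methoxy-4-(triisopropylsilyloxy)phenyl]-2,3-bis[(S)-(4-methoxyphenyl)(triethylsilyloxy)methyl]butane-1,4-dione, epimer mixture at C2 and C3 | COc1ccc([C@@H](O[Si](CC)(CC)CC)C(C(=O)c2c(F)cc(O[Si](C(C)C)(C(C)C)C(C)C)cc2OC)C(C(=O)c2c(F)cc(O[Si](C(C)C)(C(C)C)C(C)C)cc2OC)[C@H](O[Si](CC)(CC)CC)c2ccc(OC)cc2)cc1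
F3 | step 5 | 1,4-bis[2-fluoro-6-methoxy-4-(triisopropylsilyloxy)phenyl]-2,3-bis[(S)-hydroxy(4-methoxyphenyl)methyl]butane-1,4-dione, epimer mixture at C2 and C3 | COc1ccc([C@@H](O)C(C(=O)c2c(F)cc(O[Si](C(C)C)(C(C)C)C(C)C)cc2OC)C(C(=O)c2c(F)cc(O[Si](C(C)C)(C(C)C)C(C)C)cc2OC)[C@H](O)c2ccc(OC)cc2)cc1
F4 | step 5 | (2S,2''S)-5,5''-dimethoxy-2,2''-bis(4-methoxyphenyl)-7,7''-bis(triisopropylsilyloxy)-3,3''-bichroman-4,4''-dione, epimer mixture at C3 and C3'' | COc1ccc([C@H]2Oc3cc(O[Si](C(C)C)(C(C)C)C(C)C)cc(OC)c3C(=O)C2C2C(=O)c3c(OC)cc(O[Si](C(C)C)(C(C)C)C(C)C)cc3O[C@@H]2c2ccc(OC)cc2)cc1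
F5 | step 6 | (2S)-5-methoxy-2-(4-methoxyphenyl)-7-(triisopropylsilyloxy)chroman-4-one | COc1ccc([C@@H]2CC(=O)c3c(OC)cc(O[Si](C(C)C)(C(C)C)C(C)C)cc3O2)cc1
F6 | step 6 | (2S)-5-methoxy-2-(4-methoxyphenyl)-7-(triisopropylsilyloxy)-4-(trimethylsilyloxy)-2H-chromene | COc1ccc([C@@H]2C=C(O[Si](C)(C)C)c3c(OC)cc(O[Si](C(C)C)(C(C)C)C(C)C)cc3O2)cc1
F7 | step 4 | 1-[2-fluoro-6-methoxy-4-(triisopropylsilyloxy)phenyl]ethan-1-one | CC(=O)c1c(F)cc(O[Si](C(C)C)(C(C)C)C(C)C)cc1OC
F8 | step 4 | {1-[2-fluoro-6-methoxy-4-(triisopropylsilyloxy)phenyl]ethenyloxy}trimethylsilane | C=C(O[Si](C)(C)C)c1c(F)cc(O[Si](C(C)C)(C(C)C)C(C)C)cc1OC
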